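**Plan**

1. Cuts: the 16 O-benzyl bonds; then the three interflavan bonds C4(unit B)–C6(catechin), C4(unit D)–C8(catechin) and C4(unit A)–C6(unit B); then, in the one fisetinidol monomer that supplies units A, B and D, the aryl ether bond O1–C8a and the C2–C(aryl) bond, back to a tyrosine. (Unit A = terminal fisetinidol on C6 of unit B; unit B = fisetinidol on catechin C6; unit D = fisetinidol on catechin C8.)
2. Enabling feature: in each fisetinidol unit ring A has its hydroxyl at C7 para to C4a and its ether oxygen at C8a ortho to C4a, so ring A with C4 and C3 is the 4-hydroxyphenyl-propanoid skeleton of tyrosine. Once that phenol is dearomatized to a para-quinol, C8a is a dienone β-carbon six atoms from the C2 hydroxyl, and the temporary C4a–OH leaves as water to restore the arene.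
3. Forward: tyrosine-derived α-benzyloxy Weinreb amide + ring-B Grignard → ketone → anti alcohol → para-quinol → pyran ring closed on the dienone and ring A re-formed (step 8) → C4 activated through the 7-OH para-quinone methide → A–B dimer (4α→6) and D–catechin dimer (4α→8) → union at catechin C6 → hydrogenolysis.
4. Stereochemistry: C3 from L-tyrosine (retentive diazotization); C2 by chelation-controlled ketone reduction (anti, hence 2,3-trans); each C4 by attack on a planar benzylic cation anti to the 3-benzyloxy group (3,4-trans, 4α); catechin from the chiral pool.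

Key step: step 8

Remark on the chemistry: compounds 16, 17 and 18 are carried as C4-epimer mixtures (C4 undefined in their SMILES) because this centre becomes a planar cation before each interflavan bond forms; ketol 13 is a mixture of the two cis-fused diastereomers, whose ring-fusion centres vanish on aromatization.

**Route**

Step 1
Reactants: 1 O-tert-butyl-L-tyrosine
Product: 2 (S)-3-(4-tert-butoxyphenyl)-2-hydroxypropanoic acid
Conditions: NaNO2, 0.5 M H2SO4, H2O–1,4-dioxane, 0 °C to rt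
Reagents that add atoms: water, O
Why: Diazotization of an α-amino acid, in which the carboxylate displaces N2 to an α-lactone that water opens, so two inversions give net retention (S) at the future C3; cold dilute aqueous acid should spare the aryl tert-butyl ether.

Step 2
Reactants: 2 (S)-3-(4-tert-butoxyphenyl)-2-hydroxypropanoic acid
Product: 3 (S)-2-(benzyloxy)-3-(4-tert-butoxyphenyl)propanoic acid
Conditions: NaH (2.3 equiv), BnBr (1.1 equiv), THF–DMF, 0 °C to rt; then 1 M HCl
Reagents that add atoms: benzyl bromide, BrCc1ccccc1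
Why: Williamson etherification of the carboxylate–alkoxide dianion, where the alkoxide is the only strong nucleophile and the carboxylate prevents α-deprotonation; the benzyl ether later blocks O3 from conjugate addition and is the chelating group for step 6.

Step 3
Reactants: 3 (S)-2-(benzyloxy)-3-(4-tert-butoxyphenyl)propanoic acid
Product: 5 Weinreb amide (S)-2-(benzyloxy)-3-(4-tert-butoxyphenyl)-N-methoxy-N-methylpropanamide, via acyl imidazole 4 (not isolated)
Conditions: CDI, CH2Cl2, rt; then MeNHOMe·HCl, rt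
Reagents that add atoms: N,O-dimethylhydroxylamine hydrochloride, CNOC.Cl
Why: Acyl imidazole formation and aminolysis (Weinreb amide synthesis) run without a base strong enough to epimerize the α-alkoxy centre.

Step 4
Reactants: 5 Weinreb amide; 6 4-bromo-1,2-bis(benzyloxy)benzene
Product: 8 (S)-2-(benzyloxy)-1-[3,4-bis(benzyloxy)phenyl]-3-(4-tert-butoxyphenyl)propan-1-one, via arylmagnesium bromide 7 (not isolated)
Conditions: 6, Mg, THF, reflux; then 5, THF, 0 °C; aq. NH4Cl
Reagents that add atoms: none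
Why: Weinreb ketone synthesis, in which the chelated tetrahedral magnesium adduct stops at single addition and shields the α-centre from enolization until the quench.

Step 5
Reactants: 8 (S)-2-(benzyloxy)-1-[3,4-bis(benzyloxy)phenyl]-3-(4-tert-butoxyphenyl)propan-1-one
Product: 9 (S)-2-(benzyloxy)-1-[3,4-bis(benzyloxy)phenyl]-3-(4-hydroxyphenyl)propan-1-one
Conditions: TFA–CH2Cl2 (1:4), 0 °C to rt
Reagents that add atoms: none
Why: Acidolysis of the aryl tert-butyl ether by loss of 2-methylpropene, placed before the acid-labile benzylic alcohol exists; the benzyl ethers on the deactivated aroyl ring tolerate brief TFA.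

Step 6
Reactants: 9 (S)-2-(benzyloxy)-1-[3,4-bis(benzyloxy)phenyl]-3-(4-hydroxyphenyl)propan-1-one
Product: 10 (1R,2S)-2-(benzyloxy)-1-[3,4-bis(benzyloxy)phenyl]-3-(4-hydroxyphenyl)propan-1-ol
Conditions: Zn(BH4)2, Et2O–CH2Cl2, −40 to 0 °C; aq. NH4Cl
Reagents that add atoms: none
Why: Chelation-controlled hydride reduction of an α-alkoxy ketone, in which zinc bridges the carbonyl and benzyloxy oxygens and hydride enters past the α-hydrogen, setting the new carbinol centre (future C2, R) anti to C3.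

Step 7
Reactants: 10 (1R,2S)-2-(benzyloxy)-1-[3,4-bis(benzyloxy)phenyl]-3-(4-hydroxyphenyl)propan-1-ol
Product: 12 para-quinol 4-[(2S,3R)-2-(benzyloxy)-3-[3,4-bis(benzyloxy)phenyl]-3-hydroxypropyl]-4-hydroxycyclohexa-2,5-dien-1-one, via para-peroxyquinol 11 (not isolated)
Conditions: KHSO5 (as Oxone, 2KHSO5·KHSO4·K2SO4), NaHCO3, MeCN–H2O, rt; then Me2S, 0 °C
Reagents that add atoms: potassium peroxymonosulfate, [K+].[O-]S(=O)(=O)OO
Why: Oxidative dearomatization of a para-alkylphenol by singlet oxygen from bicarbonate-buffered peroxymonosulfate, then reduction of the hydroperoxide; a non-cationic oxidant is chosen so that the free benzylic hydroxyl cannot capture a phenoxonium ion at the ipso carbon as a spiroether.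

Step 8
Reactants: 12 para-quinol
Product: 14 3,3',4'-tri-O-benzylfisetinidol (2R,3S)-3-(benzyloxy)-2-[3,4-bis(benzyloxy)phenyl]-3,4-dihydro-2H-chromen-7-ol, via cis-fused ketol 13 (not isolated)
Conditions: KOt-Bu (0.1 equiv), THF, 0 °C; then TsOH·H2O (0.4 equiv), 45 °C
Reagents that add atoms: none
Why: Catalytic alkoxide makes the C2 hydroxyl add to one β-carbon of the cross-conjugated dienone (the future C8a) in a 6-exo-trig oxa-Michael closure of the pyran ring, giving cis-fused ketol 13. Acid then enolizes the β-alkoxy ketone towards C8 and ionizes the tertiary C4a–OH of the resulting dienol, and loss of the C8a proton from this hydroxyarenium ion restores ring A as a phenol, so the temporary C4a–O bond made in step 7 leaves as water. The closest known reaction types are the intramolecular oxa-Michael cyclization of tyrosol-derived para-quinols to cis-fused hydrobenzofuranones and the conjugate addition–dehydration of para-quinols that gives meta-substituted phenols. The two sp3 centres formed at the ring fusion (cis because the tether delivers oxygen to its own face) are erased on aromatization, while C2 and C3 keep their configuration since no bond to them is made or broken, so the anti relationship of 10 becomes 2,3-trans. The step needs chemoselectivity between the two oxygen nucleophiles and between cyclization and rearrangement: O3 is benzylated so only the six-membered ring can close, both diastereotopic enone arms converge on the same arene, and the dienone is consumed under base before acid is admitted, which removes the substrate for dienone–phenol migration and shortens acid exposure of the benzylic C2–O bond.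

Step 9
Reactants: 14 3,3',4'-tri-O-benzylfisetinidol
Product: 16 3,3',4'-tri-O-benzyl-4-(2-ethoxyethoxy)fisetinidol, via para-quinone methide 15 (not isolated)
Conditions: DDQ (1.05 equiv), 2-ethoxyethanol–CH2Cl2 (1:4), 0 °C
Reagents that add atoms: 2-ethoxyethanol, OCCOCC
Why: Benzylic oxidation of a para-alkylphenol by DDQ, in which the free 7-OH para to C4 is dehydrogenated to the para-quinone methide and the alcohol adds 1,6 at C4; C4 is the only benzylic position para to a free phenol, so the benzyl-protected ring B and C2 are not touched.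

Step 10
Reactants: 16 3,3',4'-tri-O-benzyl-4-(2-ethoxyethoxy)fisetinidol
Product: 17 3,7,3',4'-tetra-O-benzyl-4-(2-ethoxyethoxy)fisetinidol
Conditions: BnBr, K2CO3, DMF, rt
Reagents that add atoms: benzyl bromide, BrCc1ccccc1
Why: Williamson benzylation of the phenoxide at room temperature, fast relative to any expulsion of the 4-alkoxide.

Step 11
Reactants: 17 3,7,3',4'-tetra-O-benzyl-4-(2-ethoxyethoxy)fisetinidol
Product: 18 3,7,3',4'-tetra-O-benzyl-4-(2,6-dimethylphenylsulfanyl)fisetinidol
Conditions: 2,6-dimethylbenzenethiol (3 equiv), BF3·OEt2 (0.3 equiv), CH2Cl2, −78 to −30 °C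
Reagents that add atoms: 2,6-dimethylbenzenethiol, Cc1cccc(C)c1S
Why: Lewis-acid ionization of the 4-alkoxy group to the 2,4-dioxygenated benzylic cation and SN1 capture by the thiol, giving a latent electrophile that is inert to hard Lewis acids but answers to thiophilic silver salts.

Step 12
Reactants: 17 3,7,3',4'-tetra-O-benzyl-4-(2-ethoxyethoxy)fisetinidol; 18 3,7,3',4'-tetra-O-benzyl-4-(2,6-dimethylphenylsulfanyl)fisetinidol
Product: 19 tetra-O-benzylfisetinidol-(4α→6)-tetra-O-benzyl-4-(2,6-dimethylphenylsulfanyl)fisetinidol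
Conditions: 18 (3 equiv, excess recovered), BF3·OEt2 (0.3 equiv), CH2Cl2, −78 to −40 °C
Reagents that add atoms: none
Why: Friedel–Crafts alkylation in which the C4 cation from 17 is attacked by C6 of 18 (para to O1, ortho to 7-OBn, less hindered than C8) on the α-face anti to the 3-benzyloxy group, setting C4 of unit A as 4α; excess 18 suppresses self-condensation and the arylsulfanyl group survives the hard Lewis acid.

Step 13
Reactants: 20 (+)-catechin
Product: 21 5,7,3',4'-tetra-O-benzyl-(+)-catechin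
Conditions: BnBr (4.4 equiv), K2CO3, DMF, 0 °C to rt
Reagents that add atoms: benzyl bromide, BrCc1ccccc1
Why: Williamson benzylation of the four phenols, leaving the less acidic 3-OH free.

Step 14
Reactants: 17 3,7,3',4'-tetra-O-benzyl-4-(2-ethoxyethoxy)fisetinidol; 21 5,7,3',4'-tetra-O-benzyl-(+)-catechin
Product: 22 tetra-O-benzylfisetinidol-(4α→8)-tetra-O-benzylcatechin
Conditions: 21 (3 equiv, excess recovered), TMSOTf (0.2 equiv), CH2Cl2, −78 °C
Reagents that add atoms: none
Why: Friedel–Crafts alkylation at C8, the most nucleophilic position of the phloroglucinol-type ring of 21, with α-face attack anti to the 3-benzyloxy group setting C4 of unit D as 4α.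

Step 15
Reactants: 19 A–B dimer thioether; 22 D–catechin dimer
Product: 23 hexadeca-O-benzyl tetraflavanoid
Conditions: 22 (2 equiv), AgBF4 (2.5 equiv), 2,6-di-tert-butyl-4-methylpyridine, 4 Å MS, CH2Cl2–THF, −40 to 0 °C
Reagents that add atoms: none
Why: Thiophilic silver activation ionizes the C4–S bond of unit B, and the only position of 22 activated by three oxygens (catechin C6) attacks anti to the 3-benzyloxy group to give the 4α→6 bond (Friedel–Crafts alkylation), with the hindered pyridine buffering acid so that existing interflavan bonds are not cleaved.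

Step 16
Reactants: 23 hexadeca-O-benzyl tetraflavanoid
Product: 24 fisetinidol-(4α→6)-fisetinidol-(4α→6)-[fisetinidol-(4α→8)]-catechin (target)
Conditions: H2 (1 atm), Pd(OH)2/C, THF–MeOH–H2O, rt
Reagents that add atoms: none
Why: Global hydrogenolysis of the sixteen benzyl ethers, conditions under which the benzylic C2–O1 and C4–aryl bonds of flavans are expected to survive and no stereocentre is touched.

**Compound list**

1 | O-tert-butyl-L-tyrosine | N[C@@H](Cc1ccc(OC(C)(C)C)cc1)C(=O)O | starting material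
2 | (S)-3-(4-tert-butoxyphenyl)-2-hydroxypropanoic acid | OC(=O)[C@@H](O)Cc1ccc(OC(C)(C)C)cc1 | intermediate
3 | (S)-2-(benzyloxy)-3-(4-tert-butoxyphenyl)propanoic acid | OC(=O)[C@@H](OCc1ccccc1)Cc1ccc(OC(C)(C)C)cc1 | intermediate
4 | acyl imidazole, (S)-2-(benzyloxy)-3-(4-tert-butoxyphenyl)-1-(imidazol-1-yl)propan-1-one | O=C(n1ccnc1)[C@@H](OCc1ccccc1)Cc1ccc(OC(C)(C)C)cc1 | intermediate
5 | Weinreb amide, (S)-2-(benzyloxy)-3-(4-tert-butoxyphenyl)-N-methoxy-N-methylpropanamide | CON(C)C(=O)[C@@H](OCc1ccccc1)Cc1ccc(OC(C)(C)C)cc1 | intermediate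
6 | 4-bromo-1,2-bis(benzyloxy)benzene | Brc1ccc(OCc2ccccc2)c(OCc2ccccc2)c1 | starting material
7 | [3,4-bis(benzyloxy)phenyl]magnesium bromide | Br[Mg]c1ccc(OCc2ccccc2)c(OCc2ccccc2)c1 | intermediate
8 | (S)-2-(benzyloxy)-1-[3,4-bis(benzyloxy)phenyl]-3-(4-tert-butoxyphenyl)propan-1-one | O=C(c1ccc(OCc2ccccc2)c(OCc2ccccc2)c1)[C@@H](OCc1ccccc1)Cc1ccc(OC(C)(C)C)cc1 | intermediate
9 | (S)-2-(benzyloxy)-1-[3,4-bis(benzyloxy)phenyl]-3-(4-hydroxyphenyl)propan-1-one | O=C(c1ccc(OCc2ccccc2)c(OCc2ccccc2)c1)[C@@H](OCc1ccccc1)Cc1ccc(O)cc1 | intermediate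
10 | (1R,2S)-2-(benzyloxy)-1-[3,4-bis(benzyloxy)phenyl]-3-(4-hydroxyphenyl)propan-1-ol | O[C@H](c1ccc(OCc2ccccc2)c(OCc2ccccc2)c1)[C@@H](OCc1ccccc1)Cc1ccc(O)cc1 | intermediate
11 | para-peroxyquinol, 4-[(2S,3R)-2-(benzyloxy)-3-[3,4-bis(benzyloxy)phenyl]-3-hydroxypropyl]-4-hydroperoxycyclohexa-2,5-dien-1-one | O[C@H](c1ccc(OCc2ccccc2)c(OCc2ccccc2)c1)[C@@H](OCc1ccccc1)CC1(OO)C=CC(=O)C=C1 | intermediate
12 | para-quinol, 4-[(2S,3R)-2-(benzyloxy)-3-[3,4-bis(benzyloxy)phenyl]-3-hydroxypropyl]-4-hydroxycyclohexa-2,5-dien-1-one | O[C@H](c1ccc(OCc2ccccc2)c(OCc2ccccc2)c1)[C@@H](OCc1ccccc1)CC1(O)C=CC(=O)C=C1 | intermediate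
13 | cis-fused ketol, (2R,3S)-3-(benzyloxy)-2-[3,4-bis(benzyloxy)phenyl]-4a-hydroxy-2,3,4,4a,8,8a-hexahydro-7H-chromen-7-one (both cis-fused diastereomers at C4a/C8a) | O1[C@H](c3ccc(OCc4ccccc4)c(OCc4ccccc4)c3)[C@@H](OCc3ccccc3)CC2(O)C=CC(=O)CC12 | intermediate
14 | 3,3',4'-tri-O-benzylfisetinidol, (2R,3S)-3-(benzyloxy)-2-[3,4-bis(benzyloxy)phenyl]-3,4-dihydro-2H-chromen-7-ol | Oc1ccc2c(c1)O[C@H](c1ccc(OCc3ccccc3)c(OCc3ccccc3)c1)[C@@H](OCc1ccccc1)C2 | intermediate
15 | para-quinone methide, (2R,3S)-3-(benzyloxy)-2-[3,4-bis(benzyloxy)phenyl]-2,3-dihydro-7H-chromen-7-one | O1[C@H](c3ccc(OCc4ccccc4)c(OCc4ccccc4)c3)[C@@H](OCc3ccccc3)C=C2C=CC(=O)C=C12 | intermediate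
16 | 3,3',4'-tri-O-benzyl-4-(2-ethoxyethoxy)fisetinidol (2R,3S; 7-OH free; C4 epimers) | Oc1ccc2c(c1)O[C@H](c1ccc(OCc3ccccc3)c(OCc3ccccc3)c1)[C@@H](OCc1ccccc1)C2OCCOCC | intermediate
17 | 3,7,3',4'-tetra-O-benzyl-4-(2-ethoxyethoxy)fisetinidol (2R,3S; C4 epimers) | c1ccccc1COc1ccc2c(c1)O[C@H](c1ccc(OCc3ccccc3)c(OCc3ccccc3)c1)[C@@H](OCc1ccccc1)C2OCCOCC | intermediate
18 | 3,7,3',4'-tetra-O-benzyl-4-(2,6-dimethylphenylsulfanyl)fisetinidol (2R,3R; C4 epimers) | c1ccccc1COc1ccc2c(c1)O[C@H](c1ccc(OCc3ccccc3)c(OCc3ccccc3)c1)[C@@H](OCc1ccccc1)C2Sc1c(C)cccc1C | intermediate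
19 | 3,7,3',4'-tetra-O-benzylfisetinidol-(4α→6)-3,7,3',4'-tetra-O-benzyl-4-(2,6-dimethylphenylsulfanyl)fisetinidol (upper unit 2,3-trans-3,4-trans) | c5ccccc5COc1ccc2c(c1)O[C@H](c1ccc(OCc5ccccc5)c(OCc5ccccc5)c1)[C@@H](OCc5ccccc5)[C@@H]2c1cc2c(cc1OCc5ccccc5)O[C@H](c1ccc(OCc5ccccc5)c(OCc5ccccc5)c1)[C@@H](OCc5ccccc5)C2Sc1c(C)cccc1C | intermediate
20 | (+)-catechin, (2R,3S) | Oc1cc(O)c2c(c1)O[C@H](c1ccc(O)c(O)c1)[C@@H](O)C2 | starting material
21 | 5,7,3',4'-tetra-O-benzyl-(+)-catechin | c1c(OCc5ccccc5)c2c(cc1OCc5ccccc5)O[C@H](c1ccc(OCc5ccccc5)c(OCc5ccccc5)c1)[C@@H](O)C2 | intermediate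
22 | 3,7,3',4'-tetra-O-benzylfisetinidol-(4α→8)-5,7,3',4'-tetra-O-benzylcatechin | c1c(OCc5ccccc5)c2c(c([C@@H]3c4ccc(OCc5ccccc5)cc4O[C@H](c4ccc(OCc5ccccc5)c(OCc5ccccc5)c4)[C@H]3OCc5ccccc5)c1OCc5ccccc5)O[C@H](c1ccc(OCc5ccccc5)c(OCc5ccccc5)c1)[C@@H](O)C2 | intermediate
23 | hexadeca-O-benzyl tetraflavanoid: tetra-O-benzylfisetinidol-(4α→6)-tetra-O-benzylfisetinidol-(4α→6)-[tetra-O-benzylfisetinidol-(4α→8)]-5,7,3',4'-tetra-O-benzylcatechin | c5ccccc5COc1ccc2c(c1)O[C@H](c1ccc(OCc5ccccc5)c(OCc5ccccc5)c1)[C@@H](OCc5ccccc5)[C@@H]2c1cc2c(cc1OCc5ccccc5)O[C@H](c1ccc(OCc5ccccc5)c(OCc5ccccc5)c1)[C@@H](OCc5ccccc5)[C@@H]2c1c(OCc5ccccc5)c2c(c([C@@H]3c4ccc(OCc5ccccc5)cc4O[C@H](c4ccc(OCc5ccccc5)c(OCc5ccccc5)c4)[C@H]3OCc5ccccc5)c1OCc5ccccc5)O[C@H](c1ccc(OCc5ccccc5)c(OCc5ccccc5)c1)[C@@H](O)C2 | intermediate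
24 | fisetinidol-(4α→6)-fisetinidol-(4α→6)-[fisetinidol-(4α→8)]-catechin | Oc1ccc2c(c1)O[C@H](c1ccc(O)c(O)c1)[C@@H](O)[C@@H]2c1cc2c(cc1O)O[C@H](c1ccc(O)c(O)c1)[C@@H](O)[C@@H]2c1c(O)c2c(c([C@@H]3c4ccc(O)cc4O[C@H](c4ccc(O)c(O)c4)[C@H]3O)c1O)O[C@H](c1ccc(O)c(O)c1)[C@@H](O)C2 | target

**Count and risks**

Total step count: 16. Longest linear sequence: 14 steps (steps 1–12, 15 and 16); steps 13 and 14 form the catechin branch.

Step 8. The acid stage may be diverted by retro-Michael reopening of the pyran ring, by ionization of the benzylic C2–O bond with loss of C2 configuration, or by alkyl migration in any dienone that re-forms. The fallback sets out from 12 and returns at 14. The cascade would be stopped after the base stage and ketol 13 isolated. Its C4a hydroxyl would then be removed without acid by thermal syn-elimination of the derived sulfamate with the Burgess reagent (THF, 50 °C). The cis ring fusion places the C8a hydrogen syn to the leaving group, and the resulting 2,4-dienone tautomerizes to phenol 14. This fallback makes no new compound (F0).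

Step 15. Attack at the crowded catechin C6 between two benzyloxy groups may be slow, so the cation could be consumed by self-condensation or by the resorcinol-type rings (poor site-selectivity). The fallback sets out from 17, 19 and 20 and returns at 24. It uses catechin unprotected as the nucleophilic hub, whose free-phenol ring is less hindered. Compound 17 and excess 20 (BF3·OEt2, THF–CH2Cl2, 0 °C) should give tetra-O-benzylfisetinidol-(4α→8)-catechin F1. Union of F1 with 19 under neutral thiophilic conditions (AgBF4, 2,6-di-tert-butyl-4-methylpyridine, THF, 0 °C) should give the dodeca-O-benzyl tetraflavanoid with a free catechin unit F2. Hydrogenolysis (H2, Pd(OH)2/C) then gives 24.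

Step 12. The electrophile may self-condense through its own ring A and the dimer may be alkylated again, eroding the yield of the 4→6 dimer. The fallback sets out from 17 and returns at 24. It caps the electrophile with bromine: 17 and N-bromosuccinimide (CH2Cl2, −20 °C) should give the 6-bromo electrophile F3. Near-equimolar coupling of F3 with 18 (BF3·OEt2, CH2Cl2, −78 °C) should give the bromo-capped dimer thioether F4. Union of F4 with 22 as in step 15 should give the bromo-capped protected tetraflavanoid F5. Hydrogenolysis with H2, Pd(OH)2/C and Et3N removes the bromine together with the benzyl ethers to give 24.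

**Further compounds**

F0 | step 8 | none | none
F1 | step 15 | 3,7,3',4'-tetra-O-benzylfisetinidol-(4α→8)-(+)-catechin | c1c(O)c2c(c([C@@H]3c4ccc(OCc5ccccc5)cc4O[C@H](c4ccc(OCc5ccccc5)c(OCc5ccccc5)c4)[C@H]3OCc5ccccc5)c1O)O[C@H](c1ccc(O)c(O)c1)[C@@H](O)C2
F2 | step 15 | dodeca-O-benzyl tetraflavanoid with unprotected catechin unit | c5ccccc5COc1ccc2c(c1)O[C@H](c1ccc(OCc5ccccc5)c(OCc5ccccc5)c1)[C@@H](OCc5ccccc5)[C@@H]2c1cc2c(cc1OCc5ccccc5)O[C@H](c1ccc(OCc5ccccc5)c(OCc5ccccc5)c1)[C@@H](OCc5ccccc5)[C@@H]2c1c(O)c2c(c([C@@H]3c4ccc(OCc5ccccc5)cc4O[C@H](c4ccc(OCc5ccccc5)c(OCc5ccccc5)c4)[C@H]3OCc5ccccc5)c1O)O[C@H](c1ccc(O)c(O)c1)[C@@H](O)C2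
F3 | step 12 | 6-bromo-3,7,3',4'-tetra-O-benzyl-4-(2-ethoxyethoxy)fisetinidol (C4 epimers) | c1ccccc1COc1c(Br)cc2c(c1)O[C@H](c1ccc(OCc3ccccc3)c(OCc3ccccc3)c1)[C@@H](OCc1ccccc1)C2OCCOCC
F4 | step 12 | 6-bromo-tetra-O-benzylfisetinidol-(4α→6)-tetra-O-benzyl-4-(2,6-dimethylphenylsulfanyl)fisetinidol | c5ccccc5COc1c(Br)cc2c(c1)O[C@H](c1ccc(OCc5ccccc5)c(OCc5ccccc5)c1)[C@@H](OCc5ccccc5)[C@@H]2c1cc2c(cc1OCc5ccccc5)O[C@H](c1ccc(OCc5ccccc5)c(OCc5ccccc5)c1)[C@@H](OCc5ccccc5)C2Sc1c(C)cccc1C
F5 | step 12 | hexadeca-O-benzyl tetraflavanoid bearing bromine at C6 of unit A | c5ccccc5COc1c(Br)cc2c(c1)O[C@H](c1ccc(OCc5ccccc5)c(OCc5ccccc5)c1)[C@@H](OCc5ccccc5)[C@@H]2c1cc2c(cc1OCc5ccccc5)O[C@H](c1ccc(OCc5ccccc5)c(OCc5ccccc5)c1)[C@@H](OCc5ccccc5)[C@@H]2c1c(OCc5ccccc5)c2c(c([C@@H]3c4ccc(OCc5ccccc5)cc4O[C@H](c4ccc(OCc5ccccc5)c(OCc5ccccc5)c4)[C@H]3OCc5ccccc5)c1OCc5ccccc5)O[C@H](c1ccc(OCc5ccccc5)c(OCc5ccccc5)c1)[C@@H](O)C2
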